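## Retrosynthetic overview

1. The 1,4-dioxane is the only ring that has to be made. It is closed last through the C2–O1 bond: a 4-alkyl-2,6-dimethoxyphenol is dehydrogenated to its p-quinone methide, which is captured by the neighbouring ring-A phenol (sets C-2, trans to C-3).
2. The cyclisation precursor is a bis-phenolic (R)-aryl 1-arylprop-2-yl ether. It comes from its ring-A aldehyde / ring-B silyl ether by Dakin-type oxidation (CHO → OH marks the future C-8a oxygen) and desilylation.
3. The C3–O4 bond is made by Mitsunobu inversion between 5-allyl-2-hydroxy-3-methoxybenzaldehyde and an (S)-1-arylpropan-2-ol (sets C-3 as R).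
4. The aldehyde comes from eugenol by ortho-formylation. The alcohol comes from the aryl Grignard reagent of silyl-protected 4-bromo-2,6-dimethoxyphenol and (S)-propylene oxide (chiral pool).
5. Ring order: both benzene rings are bought; the dioxane ring is formed in the final step.

Assumption: reagents that only deliver a group (formaldehyde, TBSCl, mCPBA) are not numbered; 4-bromo-2,6-dimethoxyphenol and (S)-propylene oxide are taken as catalogue items.

## Route

Step 1
Reactants: 1 eugenol (4-allyl-2-methoxyphenol)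
Product: 3 2-hydroxy-3-methoxy-5-(prop-2-en-1-yl)benzaldehyde, via benzylic alcohol 2 (not isolated)
Conditions: MgCl2, Et3N, (CH2O)n, MeCN, reflux; then 1 M HCl
Reagents that add atoms: formaldehyde (from paraformaldehyde), C=O
Why: Magnesium-mediated ortho-formylation of a phenol: the chelated phenoxymagnesium species takes up formaldehyde at the only free ortho position and a second formaldehyde oxidises the benzylic alkoxide 2 to the aldehyde by hydride transfer, leaving the allyl group untouched; no stereocentre is involved.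

Step 2
Reactants: 4 4-bromo-2,6-dimethoxyphenol
Product: 5 (4-bromo-2,6-dimethoxyphenoxy)(tert-butyl)dimethylsilane
Conditions: TBSCl, imidazole, DMF, rt → 40 °C
Reagents that add atoms: tert-butyldimethylsilyl chloride (TBSCl), CC(C)(C)[Si](C)(C)Cl
Why: Standard imidazole-promoted O-silylation of a phenol; the silyl ether masks the acidic OH for Grignard formation, the Mitsunobu reaction and the peracid step and is later lost under the same mild base that cleaves the formate; no stereocentre.

Step 3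
Reactants: 5 (4-bromo-2,6-dimethoxyphenoxy)(tert-butyl)dimethylsilane; 6 (S)-2-methyloxirane
Product: 8 (2S)-1-{4-[(tert-butyldimethylsilyl)oxy]-3,5-dimethoxyphenyl}propan-2-ol, via Grignard reagent 7 (not isolated)
Conditions: Mg, THF, 50 °C; then CuI (10 mol%), 6, −30 → 0 °C; aq. NH4Cl
Reagents that add atoms: none
Why: Copper-catalysed SN2 opening of a terminal epoxide by an aryl Grignard reagent at the unsubstituted carbon; the stereocentre of 6 is not touched, so its (S) configuration is carried into 8.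

Step 4
Reactants: 3 2-hydroxy-3-methoxy-5-(prop-2-en-1-yl)benzaldehyde; 8 (2S)-1-{4-[(tert-butyldimethylsilyl)oxy]-3,5-dimethoxyphenyl}propan-2-ol
Product: 9 2-{[(2R)-1-{4-[(tert-butyldimethylsilyl)oxy]-3,5-dimethoxyphenyl}propan-2-yl]oxy}-3-methoxy-5-(prop-2-en-1-yl)benzaldehyde
Conditions: PPh3, DIAD, THF, 0 °C → rt
Reagents that add atoms: none
Why: Mitsunobu etherification in which the acidic, chelated phenol of 3 displaces the activated secondary alcohol by SN2 with inversion, turning the (S) carbinol into the (R) aryl ether that becomes C-3 of the target.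

Step 5
Reactants: 9 2-{[(2R)-1-{4-[(tert-butyldimethylsilyl)oxy]-3,5-dimethoxyphenyl}propan-2-yl]oxy}-3-methoxy-5-(prop-2-en-1-yl)benzaldehyde
Product: 11 4-{(2R)-2-[2-hydroxy-6-methoxy-4-(prop-2-en-1-yl)phenoxy]propyl}-2,6-dimethoxyphenol, via aryl formate 10 (not isolated)
Conditions: mCPBA, CH2Cl2, 0 °C → rt; then K2CO3, MeOH, rt → 40 °C (Ar); aq. NH4Cl
Reagents that add atoms: meta-chloroperoxybenzoic acid (mCPBA), OOC(=O)c1cccc(Cl)c1
Why: Baeyer–Villiger (Dakin-type) oxidation of the electron-rich ortho-alkoxybenzaldehyde proceeds by aryl migration much faster than epoxidation of the monosubstituted alkene, and carbonate-mediated methanolysis then removes both the formate and the base-labile aryl silyl ether; the stereocentre is untouched.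

Step 6
Reactants: 11 4-{(2R)-2-[2-hydroxy-6-methoxy-4-(prop-2-en-1-yl)phenoxy]propyl}-2,6-dimethoxyphenol
Product: 13 (2R,3R)-2-(4-hydroxy-3,5-dimethoxyphenyl)-5-methoxy-3-methyl-7-(prop-2-en-1-yl)-2,3-dihydro-1,4-benzodioxine, via quinone methide 12 (not isolated)
Conditions: DDQ (1.0 equiv), CH2Cl2, −20 → 0 °C
Reagents that add atoms: none
Why: DDQ abstracts hydride from the benzylic position para to the free phenol (dehydrogenation of a 4-alkylphenol to a p-quinone methide) and the ring-A phenol closes the dioxane by intramolecular oxa-1,6-conjugate addition, the fixed (R) centre at C-3 placing the aryl group trans (both substituents pseudo-equatorial, and the addition is reversible so trans is also the thermodynamic product), which gives C-2 as R.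

## Compound list

1 | eugenol (4-allyl-2-methoxyphenol) | C=CCc1ccc(O)c(OC)c1 | starting material
2 | 2-(hydroxymethyl)-6-methoxy-4-(prop-2-en-1-yl)phenol (magnesium salt, formed in situ) | C=CCc1cc(CO)c(O)c(OC)c1 | intermediate
3 | 2-hydroxy-3-methoxy-5-(prop-2-en-1-yl)benzaldehyde | C=CCc1cc(C=O)c(O)c(OC)c1 | intermediate
4 | 4-bromo-2,6-dimethoxyphenol | COc1cc(Br)cc(OC)c1O | starting material
5 | (4-bromo-2,6-dimethoxyphenoxy)(tert-butyl)dimethylsilane | COc1cc(Br)cc(OC)c1O[Si](C)(C)C(C)(C)C | intermediate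
6 | (S)-2-methyloxirane | C[C@H]1CO1 | starting material
7 | bromo{4-[(tert-butyldimethylsilyl)oxy]-3,5-dimethoxyphenyl}magnesium (formed in situ) | COc1cc([Mg]Br)cc(OC)c1O[Si](C)(C)C(C)(C)C | intermediate
8 | (2S)-1-{4-[(tert-butyldimethylsilyl)oxy]-3,5-dimethoxyphenyl}propan-2-ol | C[C@H](O)Cc1cc(OC)c(O[Si](C)(C)C(C)(C)C)c(OC)c1 | intermediate
9 | 2-{[(2R)-1-{4-[(tert-butyldimethylsilyl)oxy]-3,5-dimethoxyphenyl}propan-2-yl]oxy}-3-methoxy-5-(prop-2-en-1-yl)benzaldehyde | C[C@H](Cc1cc(OC)c(O[Si](C)(C)C(C)(C)C)c(OC)c1)Oc1c(C=O)cc(CC=C)cc1OC | intermediate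
10 | 2-{[(2R)-1-{4-[(tert-butyldimethylsilyl)oxy]-3,5-dimethoxyphenyl}propan-2-yl]oxy}-3-methoxy-5-(prop-2-en-1-yl)phenyl formate (formed in situ) | C[C@H](Cc1cc(OC)c(O[Si](C)(C)C(C)(C)C)c(OC)c1)Oc1c(OC=O)cc(CC=C)cc1OC | intermediate
11 | 4-{(2R)-2-[2-hydroxy-6-methoxy-4-(prop-2-en-1-yl)phenoxy]propyl}-2,6-dimethoxyphenol | C[C@H](Cc1cc(OC)c(O)c(OC)c1)Oc1c(O)cc(CC=C)cc1OC | intermediate
12 | 4-{(2R)-2-[2-hydroxy-6-methoxy-4-(prop-2-en-1-yl)phenoxy]propylidene}-2,6-dimethoxycyclohexa-2,5-dien-1-one (formed in situ) | C[C@H](C=C1C=C(OC)C(=O)C(OC)=C1)Oc1c(O)cc(CC=C)cc1OC | intermediate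
13 | (2R,3R)-2-(4-hydroxy-3,5-dimethoxyphenyl)-5-methoxy-3-methyl-7-(prop-2-en-1-yl)-2,3-dihydro-1,4-benzodioxine (CNP0116579.1) | C=CCc1cc(OC)c2c(c1)O[C@H](c1cc(OC)c(O)c(OC)c1)[C@@H](C)O2 | target

## Step count and risks

Total step count: 6. Longest linear sequence: 5 (steps 2, 3, 4, 5, 6 from 4 to 13); step 1 is a one-step branch.

Steps most likely to fail:

**Step 6 (oxidative ring closure).** Risks are over-oxidation of 13 (it is itself a 4-alkyl-2,6-dimethoxyphenol), attack of DDQ on the ring-A phenol, tautomerisation of 12 to the achiral enol ether (which would erode ee at C-3), and some cis isomer. The fallback sets out from 3 and comes back at 13; it closes the dioxane as a lactone and brings ring B in afterwards. Mitsunobu reaction of 3 with ethyl (S)-lactate F6 (purchased; PPh3, DIAD) gives, with inversion, ethyl (2R)-2-[2-formyl-6-methoxy-4-(prop-2-en-1-yl)phenoxy]propanoate F7. Baeyer–Villiger oxidation (mCPBA) gives the aryl formate F8, and methanolysis (K2CO3, MeOH) followed by acidification lactonises it to (3R)-5-methoxy-3-methyl-7-(prop-2-en-1-yl)-1,4-benzodioxin-2(3H)-one F9. Grignard reagent 7 adds at −78 °C to give the lactol (3R)-2-{4-[(tert-butyldimethylsilyl)oxy]-3,5-dimethoxyphenyl}-5-methoxy-3-methyl-7-(prop-2-en-1-yl)-2,3-dihydro-1,4-benzodioxin-2-ol F10. Ionic hydrogenation (Et3SiH, BF3·OEt2, CH2Cl2, −78 °C) gives the O-silyl benzodioxane F11 as a C-2 epimer mixture. TBAF removes the silyl group, and the liberated phenoxide equilibrates C-2 through the quinone methide to the trans isomer 13.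

**Step 4 (Mitsunobu).** The phenol is flanked on both sides and hydrogen-bonded, and the activated homobenzylic alcohol can eliminate to the propenylarene. The fallback sets out from 3 and comes back at 9; it forms the aryl–oxygen bond instead of the alkyl–oxygen bond. Phenol 3 is converted (Tf2O, pyridine) into 2-formyl-6-methoxy-4-(prop-2-en-1-yl)phenyl trifluoromethanesulfonate F1. Grignard reagent 7 is added (CuI cat.) to (R)-2-methyloxirane F2 (purchased) to give the enantiomeric alcohol (2R)-1-{4-[(tert-butyldimethylsilyl)oxy]-3,5-dimethoxyphenyl}propan-2-ol F3. Pd-catalysed C–O cross-coupling of F1 with F3 (RockPhos Pd G3, Cs2CO3, toluene, 90 °C) retains the carbinol configuration and returns to 9.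

**Step 5 (Dakin oxidation and unmasking).** Risks are competing epoxidation of the allyl group, sluggish cleavage of the hindered aryl silyl ether, and air-sensitivity of the bis-phenoxide. The fallback sets out from 1 and comes back at 11; it marks the future C-8a oxygen with bromine instead of a formyl group. Eugenol 1 is ortho-brominated (NBS, cat. i-Pr2NH, CH2Cl2) to 2-bromo-6-methoxy-4-(prop-2-en-1-yl)phenol F4. F4 is coupled with 8 under the Mitsunobu conditions of step 4 to give tert-butyl(4-{(2R)-2-[2-bromo-6-methoxy-4-(prop-2-en-1-yl)phenoxy]propyl}-2,6-dimethoxyphenoxy)dimethylsilane F5. Pd-catalysed hydroxylation (Pd2(dba)3, t-BuXPhos, KOH, dioxane/H2O, 100 °C), under which the aryl silyl ether is also cleaved, returns to 11.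

## Further compounds

F1 | step 4 | 2-formyl-6-methoxy-4-(prop-2-en-1-yl)phenyl trifluoromethanesulfonate | C=CCc1cc(C=O)c(OS(=O)(=O)C(F)(F)F)c(OC)c1
F2 | step 4 | (R)-2-methyloxirane (purchased) | C[C@@H]1CO1
F3 | step 4 | (2R)-1-{4-[(tert-butyldimethylsilyl)oxy]-3,5-dimethoxyphenyl}propan-2-ol | C[C@@H](O)Cc1cc(OC)c(O[Si](C)(C)C(C)(C)C)c(OC)c1
F4 | step 5 | 2-bromo-6-methoxy-4-(prop-2-en-1-yl)phenol | C=CCc1cc(Br)c(O)c(OC)c1
F5 | step 5 | tert-butyl(4-{(2R)-2-[2-bromo-6-methoxy-4-(prop-2-en-1-yl)phenoxy]propyl}-2,6-dimethoxyphenoxy)dimethylsilane | C[C@H](Cc1cc(OC)c(O[Si](C)(C)C(C)(C)C)c(OC)c1)Oc1c(Br)cc(CC=C)cc1OC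
F6 | step 6 | ethyl (S)-lactate (purchased) | CCOC(=O)[C@H](C)O
F7 | step 6 | ethyl (2R)-2-[2-formyl-6-methoxy-4-(prop-2-en-1-yl)phenoxy]propanoate | CCOC(=O)[C@@H](C)Oc1c(C=O)cc(CC=C)cc1OC
F8 | step 6 | ethyl (2R)-2-[2-(formyloxy)-6-methoxy-4-(prop-2-en-1-yl)phenoxy]propanoate | CCOC(=O)[C@@H](C)Oc1c(OC=O)cc(CC=C)cc1OC
F9 | step 6 | (3R)-5-methoxy-3-methyl-7-(prop-2-en-1-yl)-1,4-benzodioxin-2(3H)-one | C[C@H]1Oc2c(OC)cc(CC=C)cc2OC1=O
F10 | step 6 | (3R)-2-{4-[(tert-butyldimethylsilyl)oxy]-3,5-dimethoxyphenyl}-5-methoxy-3-methyl-7-(prop-2-en-1-yl)-2,3-dihydro-1,4-benzodioxin-2-ol (C-2 epimers) | C[C@H]1Oc2c(OC)cc(CC=C)cc2OC1(O)c1cc(OC)c(O[Si](C)(C)C(C)(C)C)c(OC)c1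
F11 | step 6 | tert-butyl{4-[(3R)-5-methoxy-3-methyl-7-(prop-2-en-1-yl)-2,3-dihydro-1,4-benzodioxin-2-yl]-2,6-dimethoxyphenoxy}dimethylsilane (C-2 epimers) | C[C@H]1Oc2c(OC)cc(CC=C)cc2OC1c1cc(OC)c(O[Si](C)(C)C(C)(C)C)c(OC)c1
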